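The constants used here are made up; the rest is arithmetic.

I took spring as dawn left longer, and I looked for one reckoning that would serve both flasks.

| setting | dawn | spring |
|---|---|---|
| starting material | 27 mM | 27 mM |
| rival reagent | 25.6 mM | 25.6 mM |
| gas | 14 mM (held) | 14 mM (held) |
| time | 20 min | 30 min |

    gas ⇌ partner, rate k1*(csat - [partner]) (k1 = 8.5 × 10⁻⁴ s⁻¹, csat = 14 mM)
    rival reagent → decomposed reagent (k2 = 9.2 × 10⁻⁴ s⁻¹)
    starting material + partner → target (k3 = 0.024 M⁻¹ s⁻¹)
    starting material + rival reagent → side product (k4 = 0.011 M⁻¹ s⁻¹)

- which of these there is most of at the end, counted by the starting material in it, dawn (side product / starting material / target)
- which of these there is most of at the end, counted by the starting material in it, spring (side product / starting material / target)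
- the largest of these amounts at the end, in percent of the starting material charged, dawn
- the largest of these amounts at the end, in percent of the starting material charged, spring

- at the start none of partner is dissolved
- run time (dawn): 20 min

Starting material is lost by two steps, each first order in it, so I followed one number, its loss constant (a pseudo-first-order view): the rival reagent's concentration times the constant of the side-product step, plus the partner's concentration times the constant of the target step. In the first instants no partner was dissolved, so the rival term stood by itself at 0.0169 min⁻¹.

For the middle of the run I held starting material at its charge. The rival reagent then falls with 0.0730 min⁻¹, its own decay plus its reaction with starting material, which gives a half-life of 9.49 min. The partner is fed by the gas and drained by starting material, so it climbs with 0.0899 min⁻¹ toward 56.7 % of saturation. At that half-life, I reckoned the rival term of 0.00845 min⁻¹ still larger than the partner term of 0.00657 min⁻¹. For the end of dawn the same reckoning turned the order, with the rival term at 0.00392 min⁻¹, less than the partner term at 0.00954 min⁻¹.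

Integrating each term to the end of dawn gave 0.178 from the rival reagent and 0.123 from the partner, together 0.300. This is the dose, the area under the loss constant up to the end, and the exponential of minus the dose is the fraction of starting material left. For dawn I committed to starting material as the largest, at 74.1 %. Spring's longer time gave parts of 0.206 and 0.224, a dose of 0.430, and so starting material at 65.1 %.

The forecast named starting material for dawn at 73.5 % and starting material for spring at 64 %, holding that “most of the starting material is still unreacted at both end times”.

The simulation gave starting material at 73.6 % in dawn and starting material at 64.0 % in spring. In dawn at 6.72 min, starting material was going to side product 2.0 times as fast as to target. Dawn ended with 16.0 % side product against 10.4 % target, a ratio of 1.54, where my two parts of the dose had given 1.45. For a neighbouring flask, which is dawn with 64 mM of rival reagent and all else held, I scaled the rival part by the charge and got a dose of 0.567, so a fraction of starting material left of 56.7 %. The simulation of that neighbour ended with 55.7 % of starting material.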